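## Analysis of the target

The target 15 is a resveratrol dehydrodimer built on a 2,3-dihydro-1-benzofuran, in which ring A is the benzo ring (C3a to C7a) and ring B the five-membered ring O1–C2–C3–C3a–C7a. C2 carries a 4-hydroxyphenyl group, C3 a 3,5-dihydroxyphenyl group, and C5 of ring A, para to O1, an (E)-2-(3,5-dihydroxyphenyl)ethenyl arm. The only stereocentres are the adjacent C2 and C3, both S, with the two aryl groups on opposite faces of ring B (trans), which is also the more stable relative configuration. Sensitive are the five free phenols (oxidation), the E-stilbene (light, strong acid, hydrogenation), the doubly benzylic C3–H, and above all the C2–O1 bond, a benzylic ether para to a phenol oxygen that ionises readily towards a p-quinone methide or benzyl cation, so that C2 can epimerise and ring B can open. The main difficulty is absolute control: both stereocentres are benzylic carbons with no carbonyl or other functional group nearby on which standard asymmetric methods could act, and the biosynthetic phenoxyl radical coupling offers no laboratory handle for it. A second difficulty is that every coupling and deprotection has to respect the stilbene and the labile C2–O1 bond. The strategy rests on one feature: C3 is a diarylmethine carbon (bonded to C3a of ring A and to the resorcinol ring) directly attached to C2, which is a benzylic C–H carbon on O1. Read backwards, C3 is a diaryl carbene carbon and C2 the methylene of an aryl benzyl ether, so the C2–C3 bond is the product of a 1,5 C–H insertion that closes ring B.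

## Retrosynthetic reasoning

**15 from 14 (five O–H bonds).** All phenols are carried as benzyl ethers in 14. Benzyl is chosen because it survives organomagnesium reagents, hot hydrazine, a manganese oxidant, a metal carbene, Brønsted acid and palladium. On the C2 aryl ring the para benzyloxy group also does useful work, since it makes the methylene C–H more hydridic in the key step and stabilises the C2 cation in the epimerisation. Hydrogenolysis is excluded at the end (stilbene, benzylic C2–O1 bond), so the forward step has to be a low-temperature Lewis-acid cleavage with a non-basic cation scavenger.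

**14 from 11 and 13 (C5–vinyl bond).** Cutting the bond between C5 of ring A and the stilbene carbon removes a complete resveratrol half as the simple styrene 13. It leaves on the core only a bromine atom, which is inert to every earlier step and is already present in a commercial salicylaldehyde. The forward reaction is an E-selective Mizoroki–Heck coupling. The styrene 13 comes from the aldehyde 12 by one-carbon olefination.

**11 from 10 (configuration at C2 only).** No bond is cut here. The key step delivers the kinetic cis isomer 10, whereas the target is trans. Acid can ionise only the C2–O1 bond, so C2 equilibrates to the more stable trans arrangement while C3 keeps the configuration given by the catalyst. This is placed before the Heck coupling because the bromide tolerates acid and the electron-rich stilbene would not.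

**10 from 9 (C2–C3 bond, key disconnection).** The C2–C3 bond is the only bond of ring B that joins the two stereocentres. Cutting it gives the achiral diazo compound 9, in which both carbons sit at easily reached oxidation levels: C3 as a ketone-derived diazo carbon and C2 as an ether methylene. One step then creates ring B, the C2–C3 bond and both stereocentres under catalyst control. The forward reaction must deliver a rhodium carbene to one methylene C–H only, with face selection by a chiral dirhodium tetracarboxylate.

**9 from 8 from 7 (functional group changes at C3).** The diazo group comes from dehydrogenation of the N-unsubstituted hydrazone 8, and that from the benzophenone 7. No skeletal bond is involved, and the diazo compound is made last and used at once.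

**7 from 6, and 6 from 3 and 5 (aryl–carbonyl bond).** The bond between the carbonyl carbon and the resorcinol ring is cut because the nucleophile is then the aryl Grignard reagent 5, made from the commercial bromide 4, and the electrophile is the aldehyde 3. The aryl bromide of 3 is left alone by an arylmagnesium reagent. Oxidation of the carbinol 6 restores the ketone level.

**3 from 1 and 2 (O–CH2 bond).** The ether that later becomes O1–C2 is made by alkylating the phenol 1 with the benzylic chloride 2. This brings in the 4-oxygenated aryl ring and the future C2 in one piece.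

## Alternatives that were turned down

**Alternative 1:** Both aryl–carbon bonds (C2–aryl and C3–aryl) are disconnected across the C2=C3 bond of methyl 1-benzofuran-5-carboxylate A1. In the forward step, zerovalent palladium inserts into 1-(benzyloxy)-4-iodobenzene A2, the aryl palladium iodide adds syn across C2=C3 with aryl on C2 and palladium on the benzylic C3, and that C3–palladium bond is coupled with [3,5-bis(benzyloxy)phenyl]boronic acid A3 to give the cis diaryl ester A4.
- For: three simple pieces are joined in one step and no diazo compound is needed. After syn addition the C2–H lies anti to palladium, so β-hydride elimination is blocked and interception is conceivable.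
- Against: the C2=C3 bond is part of an aromatic system, so insertion is slow. It competes with direct coupling of A2 with A3 and with rearomatising C2-arylation of A1. Absolute control would need a chiral ligand to steer an intermolecular dearomative insertion into an unactivated benzofuran, which has no secure footing. A4 is still cis and needs the same C2 epimerisation. The ester needs reduction, oxidation and a benzylic phosphonate olefination to become the stilbene, where the bromide 11 needs one Heck step.
- Comparison: on convergence and step count to the core (one step against six from 1) this alternative is clearly stronger. The chosen strategy offers instead a unimolecular key step with no competing bimolecular coupling, on an established substrate class, with connectivity fixed by a tether.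

**Alternative 2:** The O1–C2 bond is disconnected, with C2 as the electrophilic carbon of a p-quinone methide. In the forward step, constant-current anodic oxidation of methyl 3-{(1S)-1-[3,5-bis(benzyloxy)phenyl]-2-(4-hydroxyphenyl)ethyl}-4-hydroxybenzoate A5 removes two electrons and two protons from the 4-hydroxybenzyl unit, and the ortho phenol oxygen of ring A adds to the methide carbon to give the trans ester A6.
- For: the polarity is biomimetic, no metal or chemical oxidant is used, the C2 phenol is already free, and the trans relationship follows directly from the C3 centre without a separate epimerisation. On that last point it is stronger than the chosen route.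
- Against: it creates no absolute configuration. The diarylmethine centre of A5, flanked by two sterically similar aryl groups, must be made enantiopure beforehand, so the hard problem is moved, not solved, at the cost of extra steps. A5 has two phenols and an electron-rich bis(benzyloxy)phenyl ring, so phenoxyl coupling can compete at the anode. A6 still contains the oxidisable 4-hydroxybenzyl ether and can lose C2–H and C3–H to aromatise ring B, which erases both stereocentres. The ester again needs three steps to become the stilbene.
- Comparison: the chosen strategy forms the C2–C3 bond and both stereocentres from an achiral precursor in one catalytic step, and the rhodium catalyst has no means of processing its product further.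

**Alternative 3:** The C3–aryl bond and the O1–C2 bond are disconnected across the alkene of 4-hydroxy-3-[(E)-2-(4-hydroxyphenyl)ethenyl]benzaldehyde A7. In the forward step an aryl palladium species, made from A3 and divalent palladium, inserts the stilbene with aryl on C3 and palladium on C2. The C2–palladium bond ionises with help from the para hydroxyl group to a p-quinone methide, and the ring A phenol adds to C2 to give the trans aldehyde A8.
- For: the route is short. C3 would be set in the insertion by a chiral ligand, C2 falls trans on ring closure, and the C5 aldehyde is one olefination away from the stilbene. On step count and on direct access to the trans isomer it is stronger than the chosen route.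
- Against: regiochemistry depends on a small electronic difference between two oxygenated aryl groups, and the reverse insertion puts palladium next to ring A and leads elsewhere. β-Hydride elimination towards C3, the normal Heck outcome, would erase the new stereocentre. 1,2-Diaryl alkenes insert slowly. Free phenols and an aldehyde must survive oxidising palladium conditions. Enantioselective oxidative Heck arylation of such stilbenes is not established.
- Comparison: the chosen strategy offers regiochemistry dictated by the tether, since only one C–C bond can form, and an enantioselective step of a known type.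

Key step: step 6

Assumption: Rh2(S-PTAD)4, tetrakis[(S)-(1-adamantyl)(N-phthalimido)acetato]dirhodium, is taken to be the catalyst antipode that leads to the 3S series with this substrate class; if the first run shows the opposite sense, Rh2(R-PTAD)4 replaces it and nothing else changes.

## Route

Step 1
Reactants: 1 5-bromo-2-hydroxybenzaldehyde; 2 4-(benzyloxy)benzyl chloride [1-(benzyloxy)-4-(chloromethyl)benzene]
Product: 3 2-{[4-(benzyloxy)phenyl]methoxy}-5-bromobenzaldehyde
Conditions: K2CO3, DMF, 50 °C
Reagents that add atoms: none
Why: Williamson ether synthesis; the phenoxide of 1, made acidic by the ortho formyl and para bromo groups, displaces chloride from the activated benzylic halide 2 by SN2, and no other site of either partner reacts under carbonate.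

Step 2
Reactants: 3 2-{[4-(benzyloxy)phenyl]methoxy}-5-bromobenzaldehyde; 4 1,3-bis(benzyloxy)-5-bromobenzene
Product: 6 (2-{[4-(benzyloxy)phenyl]methoxy}-5-bromophenyl)[3,5-bis(benzyloxy)phenyl]methanol (racemic), via [3,5-bis(benzyloxy)phenyl]magnesium bromide 5 (not isolated)
Conditions: 4, Mg, I2 (cat.), THF, reflux; then 3, THF, 0 °C → rt; aq. NH4Cl
Reagents that add atoms: none
Why: Grignard addition; magnesium inserts into the C–Br bond of 4 and the resulting 5 adds to the aldehyde of 3, helped by chelation to the ortho ether oxygen, while an arylmagnesium bromide does not exchange with the aryl bromide of 3 at this temperature. The carbinol centre is formed racemic and is removed in step 3.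

Step 3
Reactants: 6 (2-{[4-(benzyloxy)phenyl]methoxy}-5-bromophenyl)[3,5-bis(benzyloxy)phenyl]methanol
Product: 7 (2-{[4-(benzyloxy)phenyl]methoxy}-5-bromophenyl)[3,5-bis(benzyloxy)phenyl]methanone
Conditions: MnO2 (activated, excess), CH2Cl2, rt
Reagents that add atoms: none
Why: Oxidation of a doubly benzylic secondary alcohol with activated MnO2, a neutral heterogeneous oxidant that leaves the acid-sensitive 4-alkoxybenzyl aryl ether, the benzyl ethers and the aryl bromide untouched.

Step 4
Reactants: 7 (2-{[4-(benzyloxy)phenyl]methoxy}-5-bromophenyl)[3,5-bis(benzyloxy)phenyl]methanone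
Product: 8 (2-{[4-(benzyloxy)phenyl]methoxy}-5-bromophenyl)[3,5-bis(benzyloxy)phenyl]methanone hydrazone (E/Z mixture)
Conditions: N2H4·H2O (excess), AcOH (cat.), EtOH, 90 °C, sealed tube
Reagents that add atoms: hydrazine (used as the hydrate), NN
Why: Hydrazone condensation; the ortho alkoxy group hinders the diaryl ketone, hence the excess of hydrazine (which also suppresses azine formation), acid catalysis and heating in a closed vessel. The medium is far too mild for Wolff–Kishner reduction, the unactivated aryl bromide and the ethers are inert, and both hydrazone isomers are converted in step 5.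

Step 5
Reactants: 8 (2-{[4-(benzyloxy)phenyl]methoxy}-5-bromophenyl)[3,5-bis(benzyloxy)phenyl]methanone hydrazone
Product: 9 [5-bromo-2-{[4-(benzyloxy)phenyl]methoxy}phenyl][3,5-bis(benzyloxy)phenyl]diazomethane
Conditions: MnO2 (activated, excess), CH2Cl2, 0 °C → rt, dark; filtered through Celite under Ar, solution used at once
Reagents that add atoms: none
Why: Dehydrogenation of an N-unsubstituted hydrazone to a diaryldiazomethane with MnO2; two aryl groups stabilise the diazo compound enough for it to persist in cold solution. Acid is excluded and the filtrate is used immediately, because the electron-rich diazo carbon is easily protonated and can go on to the azine.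

Step 6
Reactants: 9 [5-bromo-2-{[4-(benzyloxy)phenyl]methoxy}phenyl][3,5-bis(benzyloxy)phenyl]diazomethane
Product: 10 (2R,3S)-2-[4-(benzyloxy)phenyl]-3-[3,5-bis(benzyloxy)phenyl]-5-bromo-2,3-dihydro-1-benzofuran (cis)
Conditions: Rh2(S-PTAD)4 (1 mol%), CH2Cl2, 0 °C, slow addition of 9
Reagents that add atoms: none
Why: The nucleophilic diazo carbon of 9 binds an axial site of the dirhodium tetracarboxylate (both rhodium atoms divalent), N2 leaves, and the rhodium-bound diaryl carbene is held by the ortho ether tether next to the O–CH2–aryl group; it takes one methylene hydrogen with hydride character while the C2–C3 bond forms in the same asynchronous three-centre event, and the catalyst is released. The closest known reaction type is the enantioselective intramolecular C–H insertion of donor/donor (diaryl) rhodium carbenes into the benzylic ether C–H of aryl benzyl ethers, which gives cis-2,3-diaryl-2,3-dihydrobenzofurans, and 9 belongs to that substrate class. Ring B is closed by the C2–C3 bond in a 1,5-insertion (carbene carbon, C3a, C7a, O1, CH2), the only ring size the tether permits. C3 should become S because the chiral pocket of adamantyl and phthalimido groups around the rhodium axis exposes one face of the carbene to the methylene, so the catalyst antipode decides this centre. C2 is set in the same event: insertion goes with retention at the methylene carbon, and of its two enantiotopic hydrogens the one reached is that whose transition state turns the 4-benzyloxyphenyl group away from the ligand wall, which places it cis to the 3,5-bis(benzyloxy)phenyl group (kinetic control, 2R). The step needs site selectivity for the ether CH2 over the arene rings and the three protecting-group OCH2 groups, and chemoselectivity for insertion over azine or carbene-dimer formation. The first is secured by the substrate, since a carbene with two donor aryl groups is a weak electrophile that seeks the most hydridic C–H, here activated by O1 and the para benzyloxy group, while the meta benzyloxy groups cannot reach the carbene carbon and the para one is remote; the second is secured by adding 9 slowly so that its concentration stays low.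

Step 7
Reactants: 10 (2R,3S)-2-[4-(benzyloxy)phenyl]-3-[3,5-bis(benzyloxy)phenyl]-5-bromo-2,3-dihydro-1-benzofuran
Product: 11 (2S,3S)-2-[4-(benzyloxy)phenyl]-3-[3,5-bis(benzyloxy)phenyl]-5-bromo-2,3-dihydro-1-benzofuran (trans)
Conditions: CF3CO2H (10 equiv), CH2Cl2 (0.02 M), 0 °C → rt
Reagents that add atoms: none
Why: Acid-mediated epimerisation of a 2-(4-alkoxyphenyl)-2,3-dihydrobenzofuran under thermodynamic control; protonation at O1 and SN1 heterolysis of C2–O1 give a secondary benzylic cation stabilised by the para benzyloxy group, and the tethered phenol re-closes reversibly on either face until the trans isomer, free of the eclipsing aryl/aryl interaction, dominates. C3 has no ionisable bond and stays S, so C2 becomes S; high dilution disfavours bimolecular Friedel–Crafts capture of the cation.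

Step 8
Reactants: 12 3,5-bis(benzyloxy)benzaldehyde
Product: 13 1,3-bis(benzyloxy)-5-ethenylbenzene (3,5-bis(benzyloxy)styrene)
Conditions: Ph3PCH3Br, KOtBu, THF, 0 °C → rt
Reagents that add atoms: methyltriphenylphosphonium bromide, C[P+](c1ccccc1)(c1ccccc1)c1ccccc1.[Br-]
Why: Wittig methylenation of an aromatic aldehyde with the non-stabilised ylide; there is no stereochemical issue and the benzyl ethers are inert to the base.

Step 9
Reactants: 11 (2S,3S)-2-[4-(benzyloxy)phenyl]-3-[3,5-bis(benzyloxy)phenyl]-5-bromo-2,3-dihydro-1-benzofuran; 13 1,3-bis(benzyloxy)-5-ethenylbenzene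
Product: 14 (2S,3S)-2-[4-(benzyloxy)phenyl]-3-[3,5-bis(benzyloxy)phenyl]-5-{(E)-2-[3,5-bis(benzyloxy)phenyl]ethenyl}-2,3-dihydro-1-benzofuran
Conditions: Pd(OAc)2 (5 mol%), P(o-tol)3 (15 mol%), Et3N, DMF, 100 °C
Reagents that add atoms: none
Why: Mizoroki–Heck reaction; zerovalent palladium formed in situ from Pd(OAc)2 and the phosphine inserts into the C5–Br bond, the aryl group adds to the unsubstituted alkene carbon of 13, and syn β-hydride elimination from the conformer with the aryl groups anti gives the E-stilbene. Triethylamine takes up the HBr and is too weak a base to touch C3–H, so both stereocentres persist.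

Step 10
Reactants: 14 (2S,3S)-2-[4-(benzyloxy)phenyl]-3-[3,5-bis(benzyloxy)phenyl]-5-{(E)-2-[3,5-bis(benzyloxy)phenyl]ethenyl}-2,3-dihydro-1-benzofuran
Product: 15 5-[(2S,3S)-5-[(E)-2-(3,5-dihydroxyphenyl)ethenyl]-2-(4-hydroxyphenyl)-2,3-dihydro-1-benzofuran-3-yl]benzene-1,3-diol, (2S,3S)-trans-δ-viniferin
Conditions: BCl3 (excess), C6HMe5 (excess), CH2Cl2, −78 °C; then MeOH, −78 °C; dim light
Reagents that add atoms: none
Why: Lewis-acid cleavage of aryl benzyl ethers with BCl3 in the presence of pentamethylbenzene, a non-Lewis-basic arene that captures each benzyl cation by Friedel–Crafts alkylation before it can attack the freed resorcinol rings. At −78 °C the alkene is untouched (unlike under hydrogenolysis), and if C2–O1 ionises reversibly, re-closure returns the more stable trans isomer already in place.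

## Compound list

1 | 5-bromo-2-hydroxybenzaldehyde | O=Cc1cc(Br)ccc1O | starting material
2 | 4-(benzyloxy)benzyl chloride | ClCc1ccc(OCc2ccccc2)cc1 | starting material
3 | 2-{[4-(benzyloxy)phenyl]methoxy}-5-bromobenzaldehyde | O=Cc1cc(Br)ccc1OCc1ccc(OCc2ccccc2)cc1 | intermediate
4 | 1,3-bis(benzyloxy)-5-bromobenzene | Brc1cc(OCc2ccccc2)cc(OCc2ccccc2)c1 | starting material
5 | [3,5-bis(benzyloxy)phenyl]magnesium bromide (formed in the flask, not isolated) | Br[Mg]c1cc(OCc2ccccc2)cc(OCc2ccccc2)c1 | intermediate
6 | (2-{[4-(benzyloxy)phenyl]methoxy}-5-bromophenyl)[3,5-bis(benzyloxy)phenyl]methanol (racemic) | OC(c1cc(Br)ccc1OCc1ccc(OCc2ccccc2)cc1)c1cc(OCc2ccccc2)cc(OCc2ccccc2)c1 | intermediate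
7 | (2-{[4-(benzyloxy)phenyl]methoxy}-5-bromophenyl)[3,5-bis(benzyloxy)phenyl]methanone | O=C(c1cc(Br)ccc1OCc1ccc(OCc2ccccc2)cc1)c1cc(OCc2ccccc2)cc(OCc2ccccc2)c1 | intermediate
8 | (2-{[4-(benzyloxy)phenyl]methoxy}-5-bromophenyl)[3,5-bis(benzyloxy)phenyl]methanone hydrazone (E/Z mixture) | NN=C(c1cc(Br)ccc1OCc1ccc(OCc2ccccc2)cc1)c1cc(OCc2ccccc2)cc(OCc2ccccc2)c1 | intermediate
9 | [5-bromo-2-{[4-(benzyloxy)phenyl]methoxy}phenyl][3,5-bis(benzyloxy)phenyl]diazomethane | [N-]=[N+]=C(c1cc(Br)ccc1OCc1ccc(OCc2ccccc2)cc1)c1cc(OCc2ccccc2)cc(OCc2ccccc2)c1 | intermediate
10 | (2R,3S)-2-[4-(benzyloxy)phenyl]-3-[3,5-bis(benzyloxy)phenyl]-5-bromo-2,3-dihydro-1-benzofuran (cis) | c1ccccc1COc1ccc([C@@H]2Oc3ccc(Br)cc3[C@@H]2c2cc(OCc4ccccc4)cc(OCc4ccccc4)c2)cc1 | intermediate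
11 | (2S,3S)-2-[4-(benzyloxy)phenyl]-3-[3,5-bis(benzyloxy)phenyl]-5-bromo-2,3-dihydro-1-benzofuran (trans) | c1ccccc1COc1ccc([C@H]2Oc3ccc(Br)cc3[C@@H]2c2cc(OCc4ccccc4)cc(OCc4ccccc4)c2)cc1 | intermediate
12 | 3,5-bis(benzyloxy)benzaldehyde | O=Cc1cc(OCc2ccccc2)cc(OCc2ccccc2)c1 | starting material
13 | 1,3-bis(benzyloxy)-5-ethenylbenzene | C=Cc1cc(OCc2ccccc2)cc(OCc2ccccc2)c1 | intermediate
14 | (2S,3S)-2-[4-(benzyloxy)phenyl]-3-[3,5-bis(benzyloxy)phenyl]-5-{(E)-2-[3,5-bis(benzyloxy)phenyl]ethenyl}-2,3-dihydro-1-benzofuran | c1ccccc1COc1ccc([C@H]2Oc3ccc(/C=C/c4cc(OCc5ccccc5)cc(OCc5ccccc5)c4)cc3[C@@H]2c2cc(OCc4ccccc4)cc(OCc4ccccc4)c2)cc1 | intermediate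
15 | 5-[(2S,3S)-5-[(E)-2-(3,5-dihydroxyphenyl)ethenyl]-2-(4-hydroxyphenyl)-2,3-dihydro-1-benzofuran-3-yl]benzene-1,3-diol, (2S,3S)-trans-δ-viniferin | Oc1ccc([C@H]2Oc3ccc(/C=C/c4cc(O)cc(O)c4)cc3[C@@H]2c2cc(O)cc(O)c2)cc1 | target

## Step count and least certain steps

Total: 10 steps. Longest linear sequence: 9 steps (steps 1 to 7, 9 and 10, from 1 to 15). The styrene 13 is made in one step (step 8) off the main line.

**Step 6 (key step).** The most likely failure is partial loss of enantio- and diastereocontrol. The 4-benzyloxyphenyl group stabilises positive charge on the methylene carbon so well that hydride transfer may run ahead of C–C bond formation, and a more stepwise event leaves time for rotation before ring closure. A second failure is coupling of unreacted diazo compound with the carbene when addition is too fast. Any trans isomer formed in the insertion should be removed by chromatography before step 7, since its C3 configuration is not assured.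

Fallback, changing the source of enantiopurity from catalysis to resolution: it sets out from 9. Decomposition with the achiral dirhodium tetraacetate Rh2(OAc)4 in CH2Cl2 would give racemic cis-2-[4-(benzyloxy)phenyl]-3-[3,5-bis(benzyloxy)phenyl]-5-bromo-2,3-dihydro-1-benzofuran F1. Equilibration with CF3CO2H as in step 7 would give racemic trans-2-[4-(benzyloxy)phenyl]-3-[3,5-bis(benzyloxy)phenyl]-5-bromo-2,3-dihydro-1-benzofuran F2. Preparative chromatography on a chiral polysaccharide carbamate phase would then separate the (2S,3S) enantiomer, which is 11, from (2R,3R)-2-[4-(benzyloxy)phenyl]-3-[3,5-bis(benzyloxy)phenyl]-5-bromo-2,3-dihydro-1-benzofuran F3, which is discarded. The route is rejoined at 11.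

**Step 7.** The ring-opened cation may lose the C3 proton (E1). That would give a triarylethene and, through re-protonation, racemisation at C3. Intermolecular Friedel–Crafts capture of the cation by an electron-rich bis(benzyloxy)phenyl ring is also possible.

Fallback, moving the equilibration to the free-phenol stage where ring B opens under much milder acid through the neutral p-quinone methide: it sets out from 10. Heck coupling of 10 with 13 under the conditions of step 9 would give (2R,3S)-2-[4-(benzyloxy)phenyl]-3-[3,5-bis(benzyloxy)phenyl]-5-{(E)-2-[3,5-bis(benzyloxy)phenyl]ethenyl}-2,3-dihydro-1-benzofuran F4. Debenzylation as in step 10 would give 5-[(2R,3S)-5-[(E)-2-(3,5-dihydroxyphenyl)ethenyl]-2-(4-hydroxyphenyl)-2,3-dihydro-1-benzofuran-3-yl]benzene-1,3-diol F5. A catalytic amount of CF3CO2H in acetonitrile at rt would then equilibrate C2. The route is rejoined at 15.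

**Step 9.** Oxidative addition into the electron-rich C5–Br bond (para to O1) may be slow. That would let the catalyst decompose and allow some arylation at the internal alkene carbon.

Fallback, replacing the Heck insertion by a cross-coupling whose regiochemistry is fixed in the boron partner: it sets out from 13. Cross-metathesis of 13 with vinylboronic acid pinacol ester (second-generation Grubbs catalyst, (H2IMes)(PCy3)Cl2Ru=CHPh, CH2Cl2, 40 °C) would give 2-{(E)-2-[3,5-bis(benzyloxy)phenyl]ethenyl}-4,4,5,5-tetramethyl-1,3,2-dioxaborolane F6. Suzuki–Miyaura coupling of F6 with 11 (Pd(dppf)Cl2, K3PO4, dioxane/H2O, 80 °C) would give 14, where the route is rejoined.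

**Step 10.** Benzyl cations that escape the scavenger may C-benzylate the freed resorcinol rings. The Lewis acid may also ionise C2–O1 or protonate the stilbene and start oligomerisation, and removal of all five benzyl groups may be incomplete.

Fallback, keeping the Lewis acid away from the stilbene and making the last step a mild transesterification: it sets out from 11.
- BCl3 and C6HMe5 at −78 °C would give 5-[(2S,3S)-5-bromo-2-(4-hydroxyphenyl)-2,3-dihydro-1-benzofuran-3-yl]benzene-1,3-diol F7.
- Ac2O in pyridine would give 4-[(2S,3S)-3-[3,5-bis(acetyloxy)phenyl]-5-bromo-2,3-dihydro-1-benzofuran-2-yl]phenyl acetate F8.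
- Heck coupling of F8 under the conditions of step 9 with purchased 5-ethenyl-1,3-phenylene diacetate F9 would give penta-O-acetyl-(2S,3S)-trans-δ-viniferin F10.
- K2CO3 in MeOH at 0 °C would remove the acetates. The route is rejoined at 15.

## Further compounds

F1 | step 6 | racemic cis-2-[4-(benzyloxy)phenyl]-3-[3,5-bis(benzyloxy)phenyl]-5-bromo-2,3-dihydro-1-benzofuran, (2R,3S) and (2S,3R) in equal amounts | c1ccccc1COc1ccc([C@@H]2Oc3ccc(Br)cc3[C@@H]2c2cc(OCc4ccccc4)cc(OCc4ccccc4)c2)cc1.c1ccccc1COc1ccc([C@H]2Oc3ccc(Br)cc3[C@H]2c2cc(OCc4ccccc4)cc(OCc4ccccc4)c2)cc1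
F2 | step 6 | racemic trans-2-[4-(benzyloxy)phenyl]-3-[3,5-bis(benzyloxy)phenyl]-5-bromo-2,3-dihydro-1-benzofuran, (2S,3S) and (2R,3R) in equal amounts | c1ccccc1COc1ccc([C@H]2Oc3ccc(Br)cc3[C@@H]2c2cc(OCc4ccccc4)cc(OCc4ccccc4)c2)cc1.c1ccccc1COc1ccc([C@@H]2Oc3ccc(Br)cc3[C@H]2c2cc(OCc4ccccc4)cc(OCc4ccccc4)c2)cc1
F3 | step 6 | (2R,3R)-2-[4-(benzyloxy)phenyl]-3-[3,5-bis(benzyloxy)phenyl]-5-bromo-2,3-dihydro-1-benzofuran | c1ccccc1COc1ccc([C@@H]2Oc3ccc(Br)cc3[C@H]2c2cc(OCc4ccccc4)cc(OCc4ccccc4)c2)cc1
F4 | step 7 | (2R,3S)-2-[4-(benzyloxy)phenyl]-3-[3,5-bis(benzyloxy)phenyl]-5-{(E)-2-[3,5-bis(benzyloxy)phenyl]ethenyl}-2,3-dihydro-1-benzofuran | c1ccccc1COc1ccc([C@@H]2Oc3ccc(/C=C/c4cc(OCc5ccccc5)cc(OCc5ccccc5)c4)cc3[C@@H]2c2cc(OCc4ccccc4)cc(OCc4ccccc4)c2)cc1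
F5 | step 7 | 5-[(2R,3S)-5-[(E)-2-(3,5-dihydroxyphenyl)ethenyl]-2-(4-hydroxyphenyl)-2,3-dihydro-1-benzofuran-3-yl]benzene-1,3-diol | Oc1ccc([C@@H]2Oc3ccc(/C=C/c4cc(O)cc(O)c4)cc3[C@@H]2c2cc(O)cc(O)c2)cc1
F6 | step 9 | 2-{(E)-2-[3,5-bis(benzyloxy)phenyl]ethenyl}-4,4,5,5-tetramethyl-1,3,2-dioxaborolane | CC1(C)OB(/C=C/c2cc(OCc3ccccc3)cc(OCc3ccccc3)c2)OC1(C)C
F7 | step 10 | 5-[(2S,3S)-5-bromo-2-(4-hydroxyphenyl)-2,3-dihydro-1-benzofuran-3-yl]benzene-1,3-diol | Oc1ccc([C@H]2Oc3ccc(Br)cc3[C@@H]2c2cc(O)cc(O)c2)cc1
F8 | step 10 | 4-[(2S,3S)-3-[3,5-bis(acetyloxy)phenyl]-5-bromo-2,3-dihydro-1-benzofuran-2-yl]phenyl acetate | CC(=O)Oc1ccc([C@H]2Oc3ccc(Br)cc3[C@@H]2c2cc(OC(C)=O)cc(OC(C)=O)c2)cc1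
F9 | step 10 | 5-ethenyl-1,3-phenylene diacetate (3,5-diacetoxystyrene, purchased) | C=Cc1cc(OC(C)=O)cc(OC(C)=O)c1
F10 | step 10 | penta-O-acetyl-(2S,3S)-trans-δ-viniferin | CC(=O)Oc1ccc([C@H]2Oc3ccc(/C=C/c4cc(OC(C)=O)cc(OC(C)=O)c4)cc3[C@@H]2c2cc(OC(C)=O)cc(OC(C)=O)c2)cc1
A1 | alternative 1 | methyl 1-benzofuran-5-carboxylate | COC(=O)c1ccc2occc2c1
A2 | alternative 1 | 1-(benzyloxy)-4-iodobenzene | Ic1ccc(OCc2ccccc2)cc1
A3 | alternative 1 | [3,5-bis(benzyloxy)phenyl]boronic acid | OB(O)c1cc(OCc2ccccc2)cc(OCc2ccccc2)c1
A4 | alternative 1 | methyl (2R,3S)-cis-2-[4-(benzyloxy)phenyl]-3-[3,5-bis(benzyloxy)phenyl]-2,3-dihydro-1-benzofuran-5-carboxylate | c1ccccc1COc1ccc([C@@H]2Oc3ccc(C(=O)OC)cc3[C@@H]2c2cc(OCc4ccccc4)cc(OCc4ccccc4)c2)cc1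
A5 | alternative 2 | methyl 3-{(1S)-1-[3,5-bis(benzyloxy)phenyl]-2-(4-hydroxyphenyl)ethyl}-4-hydroxybenzoate | Oc1ccc(C[C@H](c2cc(C(=O)OC)ccc2O)c2cc(OCc3ccccc3)cc(OCc3ccccc3)c2)cc1
A6 | alternative 2 | methyl (2S,3S)-trans-3-[3,5-bis(benzyloxy)phenyl]-2-(4-hydroxyphenyl)-2,3-dihydro-1-benzofuran-5-carboxylate | Oc1ccc([C@H]2Oc3ccc(C(=O)OC)cc3[C@@H]2c2cc(OCc4ccccc4)cc(OCc4ccccc4)c2)cc1
A7 | alternative 3 | 4-hydroxy-3-[(E)-2-(4-hydroxyphenyl)ethenyl]benzaldehyde | O=Cc1ccc(O)c(/C=C/c2ccc(O)cc2)c1
A8 | alternative 3 | (2S,3S)-trans-3-[3,5-bis(benzyloxy)phenyl]-2-(4-hydroxyphenyl)-2,3-dihydro-1-benzofuran-5-carbaldehyde | Oc1ccc([C@H]2Oc3ccc(C=O)cc3[C@@H]2c2cc(OCc4ccccc4)cc(OCc4ccccc4)c2)cc1
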